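## Retrosynthetic overview

1. C7–C11: Mukaiyama aldol addition of methyl pyruvate to the ring-B ketone of acetoxy enone 8 (last step; sets C7 and C11).
2. C1–O (key step): the C1 acetate of 8 is made by relaying the ring-fusion acetoxy group of the cis-fused γ-acetoxy enone 5 from C5 to C1 (1,5-acyloxy transposition); this also frees C5 for trans-selective protonation.
3. C9–C10: ring B is closed on the prochiral quinol acetate 4 by an amine-catalysed desymmetrising intramolecular Michael addition (sets C10 and the absolute configuration).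
4. C5–O: 4 comes from acetoxylative oxidative dearomatisation of phenol 3, and 3 from Heck arylation of but-3-en-2-ol with 4-bromo-3,5-dimethylphenol.
5. Ring order: ring A is present from the start as the arene and is dearomatised in step 2; ring B is formed in step 3.

Assumption: positions are given by eudesmane locants (C1 = CH–OAc, C2 = enone C=O, C3=C4, C5 = ring-fusion CH, C6, C7 = CH bearing the side chain, C8 = ring-B C=O, C9, C10 = quaternary C, C11 = carbinol C, C14 = C10 methyl, C15 = C4 methyl), and compounds 1, 2 and 9 are taken as the cheap commercial starting materials.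

## Route

Step 1
Reactants: 1 4-bromo-3,5-dimethylphenol; 2 but-3-en-2-ol
Product: 3 4-(4-hydroxy-2,6-dimethylphenyl)butan-2-one
Conditions: Pd(OAc)2 (3 mol %), P(t-Bu)3·HBF4 (6 mol %), NaHCO3, Bu4NCl, DMF, 100 °C
Reagents that add atoms: none
Why: Heck arylation of an allylic alcohol: the arylpalladium species adds its aryl group to the terminal alkene carbon and β-hydride elimination towards the carbinol carbon gives an enol that tautomerises to the saturated methyl ketone, so no stereocentre is formed and the free phenol is tolerated.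

Step 2
Reactants: 3 4-(4-hydroxy-2,6-dimethylphenyl)butan-2-one
Product: 4 2,6-dimethyl-4-oxo-1-(3-oxobutyl)cyclohexa-2,5-dien-1-yl acetate
Conditions: PhI(OAc)2 (1.1 equiv), NaOAc, AcOH, rt
Reagents that add atoms: (diacetoxyiodo)benzene, CC(=O)OI(OC(C)=O)c1ccccc1; acetic acid (solvent that exchanges with the acetate ligands), CC(=O)O
Why: Oxidative dearomatisation of a para-alkylphenol by a trivalent-iodine reagent: the aryloxy-iodane is attacked by acetate at the para carbon, which is activated by the hydroxyl group and both flanking methyl groups, to give the mirror-symmetric (achiral) quinol acetate whose C5 acetoxy group is later relayed to C1.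

Step 3
Reactants: 4 2,6-dimethyl-4-oxo-1-(3-oxobutyl)cyclohexa-2,5-dien-1-yl acetate
Product: 5 (4aS,8aR)-4,8a-dimethyl-2,7-dioxo-1,5,6,7,8,8a-hexahydronaphthalen-4a(2H)-yl acetate
Conditions: 9-amino-9-deoxy-epi-quinidine or 9-amino-9-deoxy-epi-quinine (20 mol %, pseudo-enantiomer giving the (4aS,8aR) product), CF3CO2H (40 mol %), toluene, 40 °C
Reagents that add atoms: none
Why: Desymmetrising intramolecular Michael addition under enamine catalysis: the primary amine converts the methyl ketone into its terminal enamine, which adds 6-exo-trig to one of the two enantiotopic β-methyl enone carbons so that ring B closes with the tether-enforced cis ring fusion (C5 and C10 formed together) and the cinchona amine selects the enone that gives the (4aS,8aR) enantiomer.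

Step 4
Reactants: 5 (4aS,8aR)-4,8a-dimethyl-2,7-dioxo-1,5,6,7,8,8a-hexahydronaphthalen-4a(2H)-yl acetate
Product: 8 (1R,4aR,8aS)-4,8a-dimethyl-2,7-dioxo-1,2,4a,5,6,7,8,8a-octahydronaphthalen-1-yl acetate, via bis-TMS dienol ether 6 (not isolated), via transposed bis-TMS dienol ether 7 (not isolated)
Conditions: LiN(SiMe3)2 (2.3 equiv), Me3SiCl/Et3N (in situ quench), THF, −78 °C; then toluene, 120 °C (sealed tube); then 2 M HCl, THF, rt
Reagents that add atoms: none
Why: Proposed new method: a relayed 1,5-acyloxy transposition in which the kinetic α′-silyl dienol ether of the γ-acetoxy enone (C1=C2–C3=C4, formed by amide-base enolisation as for isophorone-type enones) turns the tertiary C5 acetate into a pentadienylic ester that on heating moves suprafacially from C5 to C1, either by one pseudopericyclic [3,5] acyloxy shift through a six-membered 1,3-dioxan-2-ylium-like array spanning C5–C10–C1 or by two consecutive [3,3] allylic-ester shifts via C3, driven by relief of the vicinal fully substituted C5/C10 pair and by the tetrasubstituted C4=C5 dienol ether that results, so that the acetate stays on the face of the C10 methyl group (C1 set as R, forming the C1–O bond of the target) and acid hydrolysis then protonates C5 anti to the axial C10 methyl group to give the trans ring fusion (C5 set as R); the closest known reaction type is the thermal [3,3] and [3,5] acyloxy shift of allylic and cyclohexadienyl (quinol) acetates, which has not been shown for γ-acyloxy enones through their silyl dienol ethers.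

Step 5
Reactants: 8 (1R,4aR,8aS)-4,8a-dimethyl-2,7-dioxo-1,2,4a,5,6,7,8,8a-octahydronaphthalen-1-yl acetate; 9 methyl pyruvate
Product: 12 methyl (2S)-2-[(2R,4aS,5R,8aR)-5-acetoxy-4a,8-dimethyl-3,6-dioxo-1,2,3,4,4a,5,6,8a-octahydronaphthalen-2-yl]-2-hydroxypropanoate, via ring-B TMS enol ether 10 (not isolated), via O-TMS aldol adduct 11 (not isolated)
Conditions: Me3SiOTf (1.1 equiv), Et3N, CH2Cl2, −78 °C, then pentane filtration; 9 (3 equiv), Cu(OTf)2 (10 mol %), (S,S)-t-Bu-box [2,2′-(propane-2,2-diyl)bis((4S)-4-tert-butyl-4,5-dihydrooxazole)] (11 mol %), THF, −78 °C; then 1 M HCl, THF, 0 °C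
Reagents that add atoms: none
Why: Mukaiyama aldol addition under a chiral divalent-copper bis(oxazoline) Lewis acid: soft enolisation silylates the unhindered ring-B ketone towards C7 (C9 is neopentylic and the α-acetoxy enone carbonyl is hindered), the enol silane then attacks through C7 along the axial trajectory anti to the axial C10 methyl group to give the kinetic 7R epimer (preserved by the low temperature and by irreversible silyl transfer to the aldolate), while the bidentate pyruvate–copper chelate is attacked on its si face under control of the (S,S)-ligand to set C11 as S.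

## Compound list

1 | 4-bromo-3,5-dimethylphenol | Cc1cc(O)cc(C)c1Br | starting material
2 | but-3-en-2-ol (racemic) | CC(O)C=C | starting material
3 | 4-(4-hydroxy-2,6-dimethylphenyl)butan-2-one | CC(=O)CCc1c(C)cc(O)cc1C | intermediate
4 | 2,6-dimethyl-4-oxo-1-(3-oxobutyl)cyclohexa-2,5-dien-1-yl acetate (achiral quinol acetate) | CC(=O)CCC1(OC(C)=O)C(C)=CC(=O)C=C1C | intermediate
5 | (4aS,8aR)-4,8a-dimethyl-2,7-dioxo-1,5,6,7,8,8a-hexahydronaphthalen-4a(2H)-yl acetate (cis-fused; ring-fusion OAc and methyl cis) | O=C1CC[C@@]2(OC(C)=O)C(C)=CC(=O)C[C@@]2(C)C1 | intermediate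
6 | (4aR,8aR)-4,8a-dimethyl-2,7-bis[(trimethylsilyl)oxy]-4a,5,8,8a-tetrahydronaphthalen-4a-yl acetate (bis-TMS dienol ether; not isolated) | C[Si](C)(C)OC1=CC[C@@]2(OC(C)=O)C(C)=CC(O[Si](C)(C)C)=C[C@@]2(C)C1 | intermediate
7 | (1R,8aS)-4,8a-dimethyl-2,7-bis[(trimethylsilyl)oxy]-1,5,8,8a-tetrahydronaphthalen-1-yl acetate (transposed bis-TMS dienol ether; not isolated) | C[Si](C)(C)OC1=CCC2=C(C)C=C(O[Si](C)(C)C)[C@H](OC(C)=O)[C@@]2(C)C1 | intermediate
8 | (1R,4aR,8aS)-4,8a-dimethyl-2,7-dioxo-1,2,4a,5,6,7,8,8a-octahydronaphthalen-1-yl acetate (trans-fused; OAc cis to the angular methyl) | O=C1CC[C@@H]2C(C)=CC(=O)[C@H](OC(C)=O)[C@@]2(C)C1 | intermediate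
9 | methyl pyruvate (methyl 2-oxopropanoate) | CC(=O)C(=O)OC | starting material
10 | (1R,4aR,8aS)-4,8a-dimethyl-2-oxo-7-[(trimethylsilyl)oxy]-1,2,4a,5,8,8a-hexahydronaphthalen-1-yl acetate (ring-B TMS enol ether; not isolated) | C[Si](C)(C)OC1=CC[C@@H]2C(C)=CC(=O)[C@H](OC(C)=O)[C@@]2(C)C1 | intermediate
11 | methyl (2S)-2-[(2R,4aS,5R,8aR)-5-acetoxy-4a,8-dimethyl-3,6-dioxo-1,2,3,4,4a,5,6,8a-octahydronaphthalen-2-yl]-2-[(trimethylsilyl)oxy]propanoate (O-TMS aldol adduct; not isolated) | COC(=O)[C@@](C)(O[Si](C)(C)C)[C@H]1C[C@@H]2C(C)=CC(=O)[C@H](OC(C)=O)[C@@]2(C)CC1=O | intermediate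
12 | methyl (2S)-2-[(2R,4aS,5R,8aR)-5-acetoxy-4a,8-dimethyl-3,6-dioxo-1,2,3,4,4a,5,6,8a-octahydronaphthalen-2-yl]-2-hydroxypropanoate (CNP0211188.1) | COC(=O)[C@@](C)(O)[C@H]1C[C@@H]2C(C)=CC(=O)[C@H](OC(C)=O)[C@@]2(C)CC1=O | target

## Step count and risks

Total steps: 5. Longest linear sequence: 5 steps (1 → 3 → 4 → 5 → 8 → 12); 2 and 9 are bought.

The three steps most likely to fail:

**Step 3.** The enamine has to attack a β,β-disubstituted enone carbon next to a fully substituted centre, so the cyclisation may be slow or poorly selective. The fallback sets out from compound 1 and comes back at compound 5. It replaces the enamine donor by a more acidic β-keto ester activated by a bifunctional hydrogen-bonding base. Aldol addition of lithiated tert-butyl acetate to acrolein gives tert-butyl 3-hydroxypent-4-enoate F1. Heck arylation of F1 with 1 under the step 1 conditions gives tert-butyl 5-(4-hydroxy-2,6-dimethylphenyl)-3-oxopentanoate F2. PhI(OAc)2 in AcOH gives tert-butyl 5-(1-acetoxy-2,6-dimethyl-4-oxocyclohexa-2,5-dien-1-yl)-3-oxopentanoate F3. The quinine squaramide 3-{[3,5-bis(trifluoromethyl)phenyl]amino}-4-{[(8α,9S)-6′-methoxycinchonan-9-yl]amino}cyclobut-3-ene-1,2-dione (10 mol %, CH2Cl2, rt) closes ring B to tert-butyl (4aR,8aS)-4a-acetoxy-5,8a-dimethyl-2,7-dioxo-1,2,3,4,4a,7,8,8a-octahydronaphthalene-1-carboxylate F4. CF3CO2H in CH2Cl2, then warming in toluene at 50 °C, removes the tert-butyl ester with decarboxylation and returns 5.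

**Step 4 (the proposed new step).** The acyloxy relay may lose to silylation at the C4 methyl group, to C-acyl transfer in the lithium enolate, or to loss of acetic acid giving the linear dienone. The fallback uses known chemistry, sets out from compound 5 and comes back at compound 8. Zn dust in AcOH at 60 °C cleaves the γ-acetoxy group reductively (vinylogous α-acyloxy ketone reduction). DBU in CH2Cl2 then brings the double bond back into conjugation, with protonation of C5 anti to the C10 methyl group, giving (4aS,8aR)-4,8a-dimethyl-4a,5,6,8-tetrahydronaphthalene-2,7(1H,8aH)-dione F5. Mn(OAc)3·2H2O in benzene/AcOH at reflux acetoxylates the enone α′ carbon (C1), and brief Et3N treatment equilibrates C1 to the equatorial acetate, giving 8.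

**Step 5.** The C7 substituent is the axial, kinetic epimer, C11 depends on catalyst control in a double-stereodifferentiating addition, and the α-acetoxy enone may compete for silylation or bind the copper catalyst. The fallback sets out from compounds 8 and 9 and comes back at compound 12. It is a direct enamine aldol without a preformed enol silane: (R)-proline (30 mol %), slow addition of methyl pyruvate, DMSO, 4 °C. Only the ring-B ketone forms an enamine (towards C7), the proline carboxylic acid delivers the pyruvate to the same axial face, and no new isolable compound is made.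

## Further compounds

F1 | step 3 | tert-butyl 3-hydroxypent-4-enoate (racemic) | C=CC(O)CC(=O)OC(C)(C)C
F2 | step 3 | tert-butyl 5-(4-hydroxy-2,6-dimethylphenyl)-3-oxopentanoate | CC(C)(C)OC(=O)CC(=O)CCc1c(C)cc(O)cc1C
F3 | step 3 | tert-butyl 5-(1-acetoxy-2,6-dimethyl-4-oxocyclohexa-2,5-dien-1-yl)-3-oxopentanoate | CC(C)(C)OC(=O)CC(=O)CCC1(OC(C)=O)C(C)=CC(=O)C=C1C
F4 | step 3 | tert-butyl (4aR,8aS)-4a-acetoxy-5,8a-dimethyl-2,7-dioxo-1,2,3,4,4a,7,8,8a-octahydronaphthalene-1-carboxylate (C1 epimers) | O=C1CC[C@@]2(OC(C)=O)C(C)=CC(=O)C[C@@]2(C)C1C(=O)OC(C)(C)C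
F5 | step 4 | (4aS,8aR)-4,8a-dimethyl-4a,5,6,8-tetrahydronaphthalene-2,7(1H,8aH)-dione | O=C1CC[C@@H]2C(C)=CC(=O)C[C@@]2(C)C1
F0 | step 5 | none | none
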